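Late in the south run, the flask that is asked about, L gains about the same amount for each doubling of the time rather than for each hour: 4.9 percentage points per doubling from 2.50 h to 4.00 h, and 4.7 points from 6.00 h to 10.0 h.

| flask | Z | Q | X | temperature | remark | time |
|---|---|---|---|---|---|---|
| south | 0.32 M | 0.32 M | 3 equiv | 110 °C | the very flask that is asked about, followed so far |  |
| north-west | 0.32 M | 0.32 M | 6 equiv | 110 °C | run made earlier |  |
| flask | 0.32 M | 0.32 M | 3.00 equiv | 110 °C |  | 15 h |

| run | time / h | L / % |
|---|---|---|
| south | 0.667 | 8.2 |
| south | 1.00 | 10.8 |
| south | 1.50 | 15.1 |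
| south | 2.50 | 20.0 |
| south | 4.00 | 23.3 |
| south | 6.00 | 26.1 |
| south | 10.0 | 29.6 |
| north-west | 0.833 | 17.4 |
| north-west | 1.50 | 25.6 |
| north-west | 2.50 | 32.0 |
| north-west | 3.00 | 34.5 |
| north-west | 4.00 | 35.7 |
| north-west | 5.00 | 38.8 |
| north-west | 6.00 | 40.1 |

(scatter of a reading: 0.5 percentage points)

- X is single-handed; Z and Q are mirror images of each other, charged as a racemate, each of them at the stated concentration
- L taken out counts as made
- the analysis behind the earlier runs scatters by 0.5 percentage points, standard deviation
- what may be going on: X <-> G; X + Z -> L; Z <-> Q; X + Q -> J
- the earlier runs do not show what temperature does; that part of a forecast is a guess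
- the handed part of X does not stay in what it makes, so the products of the two hands are mirror images too

- summer: change nothing and wait 15 h more
- noon: at 15 h take out 90% of the L then present, then wait 15 h
- dawn: at 15 h raise the temperature by 15 K, then wait 15 h

1. L, in percent of the Z and Q together first charged, at 15 h
2. which option adds most L ("none" when 2 percentage points or less is all one gets) (summer / noon / dawn / none)
3. L present, with what was taken out counted in, in percent of the Z and Q together first charged, after summer
4. L present, with what was taken out counted in, in percent of the Z and Q together first charged, after dawn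

The south curve opens steeply, with 8.2% of L in the first 0.667 h, and the north-west run, with twice the X, opens 1.70 times as fast. The knee of the south curve lies near 2.50 h: up to there, from 1.00 h, a doubling brings 7 points. By the last stretch L gains 3.5 points in 4.00 h, so the hourly gain has fallen by a factor of 14.1. That is more than the factor of 2.45 that the L made takes out of [Z], so [X] has dropped as well, and X ⇌ G offers the way. The level ahead is 50.0% if Z stays Z, and racemisation, Z ⇌ Q, may carry L past it.

The tail therefore gets one number, the doubling gain 4.8 points: the points of L added each time the clock doubles, read across the south tail from 2.50 h to 10.0 h. My own count from the last reading gives 32.4% at 15 h and, one doubling later, 37.2% after summer. L stands in the listed steps as a product, so noon counts the same. Guessing that 15 K doubles every rate, dawn reaches 40.0% and comes out best.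

The forecast stands higher: 33.2% now, 39.5% after summer, 45% after dawn, and dawn as the best option, with noon level with summer: “Removing L does nothing, because L is not in any equilibrium”.

The flask gives 31.0% at 15 h, 35.7% after summer, the same gain of 4.7 points for noon, and 41.5% after dawn, so dawn adds most, 10 points. At 15.0 h X stands at 5.23% of its charge and G at 0.604 M.

    X ⇌ G (K = 10.2, k = 0.00473 min⁻¹, Ea = 119 kJ mol⁻¹, ΔH = 34.0 kJ mol⁻¹)
    X + Z → L (k = 0.00544 M⁻¹ min⁻¹, Ea = 102 kJ mol⁻¹)
    Z ⇌ Q (k = 2.94 × 10⁻⁴ min⁻¹, Ea = 124 kJ mol⁻¹)
    X + Q → J (k = 0.00237 M⁻¹ min⁻¹, Ea = 82.0 kJ mol⁻¹)
    (constants at 110 °C)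

Started from the flask's own 31.0%, one doubling gain gives 35.8% after summer, against the 35.7% found. The same flask read at 2.5 d lies two doublings on, which gives 40.6%, and it stands at 42.8%, 2.2 points higher.

The data stem from a simulated flask on assumed constants.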